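**Retrosynthetic overview**
1. Feature: in each tetrahydroisoquinoline (isoquinoline locants) the benzene ring has its only oxygen on C8, next to fusion carbon C8a, the naphthyl group on C5, and hydrogen on C6 and C7. C4a–C5–C6–C7 is therefore the C2–C3–C4–C5 chain of a 2-alkyl-3-arylfuran, and C8a–C8 is a terminal alkyne.
2. Key disconnection: both benzene rings and both N-rings (C4a–C8a, C7–C8 and C8–O in each half) are opened together to the bis(furan–yne) 33, which a gold catalyst isomerises to 35.
3. 33 comes from a twofold Suzuki coupling of binaphthalene 31 with one furylboronate 10. Boronate 10 already holds both stereocentres: C3 from D-alaninol (aziridine opening) and C1 from an (S)-propargylic alcohol by SN2 inversion.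
4. The core (2,2'-binaphthalene locants: 1,1'-O, 6,6'-Me, 8,8'-OMe) is unsymmetrical, with one isoquinoline on C4 (half A, para to O) and the other on C5' (half B, para to OMe). It is cut at C2–C2' into bromonaphthoquinone 26, whose C4 oxygen becomes the triflate, and naphthylboronate 19; C5' is brominated while half A is still an inert quinone.
5. Ring order: naphthalene B (step 6), naphthalene A (step 10), then two benzene rings and two N-rings together (step 18). The furans are bought and consumed.

Key step: step 18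

Assumption: the SMILES fixes four stereocentres (1R,3R in both isoquinolines) and no biaryl axis, so only the centres are controlled; the atropisomers about the two isoquinoline–naphthalene axes that arise in step 18 would be separated by HPLC on 35 or 37.

**Fragment 1: furylboronate 10**

Step 1
Reactants: 1 D-alaninol
Product: 3 (R)-2-methyl-1-tosylaziridine, via N,O-ditosylate 2 (not isolated)
Conditions: TsCl (2.2 equiv), KOH, CH2Cl2–H2O, rt
Reagents that add atoms: p-toluenesulfonyl chloride, Cc1ccc(cc1)S(=O)(=O)Cl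
Why: One-pot N,O-bis-sulfonylation and base-induced 3-exo-tet SN2 closure is the standard aziridine synthesis from 2-amino alcohols, and no bond to the stereocentre is broken, so R is kept.

Step 2
Reactants: 4 3-bromofuran; 3 (R)-2-methyl-1-tosylaziridine
Product: 6 (R)-N-[1-(3-bromofuran-2-yl)propan-2-yl]-4-methylbenzenesulfonamide, via 3-bromo-2-lithiofuran 5 (not isolated)
Conditions: LiN(iPr)2, THF, −78 °C; then 3, −78 °C → rt; aq NH4Cl
Reagents that add atoms: none
Why: The amide base deprotonates 3-bromofuran only at C2 (next to O and Br, no bromine–lithium exchange), and the furyllithium opens the activated aziridine by SN2 at its CH2, so the C–N stereocentre (later C3, R) is untouched and the bromine marks furan C3 for the biaryl bond.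

Step 3
Reactants: 6 sulfonamide; 7 (S)-4-(trimethylsilyl)but-3-yn-2-ol
Product: 8 N-[(R)-1-(3-bromofuran-2-yl)propan-2-yl]-4-methyl-N-[(R)-4-(trimethylsilyl)but-3-yn-2-yl]benzenesulfonamide
Conditions: Bu3P=CHCN (1.5 equiv), 7 (1.5 equiv), toluene, 100 °C
Reagents that add atoms: none
Why: This is a Mitsunobu-type N-alkylation with the phosphorane reagent suited to weakly acidic N-alkylsulfonamides and secondary alcohols, in which SN2 displacement of the alkoxyphosphonium ion inverts the S carbinol to the R propargylic centre (later C1), the slim activated propargylic carbon eases the crowded substitution and the silyl cap blocks SN2' attack.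

Step 4
Reactants: 8 bromofuran
Product: 10 N-[(R)-1-(3-(4,4,5,5-tetramethyl-1,3,2-dioxaborolan-2-yl)furan-2-yl)propan-2-yl]-4-methyl-N-[(R)-4-(trimethylsilyl)but-3-yn-2-yl]benzenesulfonamide, via 3-lithiofuran 9 (not isolated)
Conditions: n-BuLi (1.05 equiv), THF, −78 °C, 10 min; then iPrOBpin, −78 °C → rt; aq NH4Cl
Reagents that add atoms: 2-isopropoxy-4,4,5,5-tetramethyl-1,3,2-dioxaborolane, CC(C)OB1OC(C)(C)C(C)(C)O1
Why: Bromine–lithium exchange at −78 °C is faster than any deprotonation of the side chain, and borate trapping should give the pinacol boronate without touching either stereocentre or the silylalkyne.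

**Fragment 2: naphthylboronate 19 (half B)**

Step 5
Reactants: 11 (E)-but-2-enoyl chloride
Product: 12 (E)-N,N-diethylbut-2-enamide
Conditions: Et2NH, Et3N, CH2Cl2, 0 °C → rt
Reagents that add atoms: diethylamine, CCNCC
Why: This is a simple N-acylation of a secondary amine by an acid chloride.

Step 6
Reactants: 13 1-bromo-3-methoxy-5-methylbenzene; 12 (E)-N,N-diethylbut-2-enamide
Product: 16 8-methoxy-6-methylnaphthalen-1-ol, via lithium dienolate 14 (not isolated), via 3-methoxy-5-methylbenzyne 15 (not isolated)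
Conditions: LiN(iPr)2 (3.5 equiv), 12 (1.6 equiv), THF, −78 °C; then 13, −78 °C → rt; aq HCl
Reagents that add atoms: none
Why: In this aryne annulation with a lithiated α,β-unsaturated amide (formal [4+2]) the base removes H2 of 13 between Br and OMe, loss of LiBr gives 15, the γ-carbon of 14 adds meta to the methoxy group as is the rule for 3-alkoxyarynes, and the aryl anion next to OMe acylates on the amide, so after loss of diethylamide and tautomerisation the new OH lies peri to OMe.

Step 7
Reactants: 16 8-methoxy-6-methylnaphthalen-1-ol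
Product: 17 8-methoxy-1-(methoxymethoxy)-6-methylnaphthalene
Conditions: NaH, MOMCl, DMF, 0 °C → rt
Reagents that add atoms: chloromethyl methyl ether, COCCl
Why: Williamson-type O-alkylation of the naphtholate installs an acetal that protects the naphthol and also serves as the directing group of step 8.

Step 8
Reactants: 17 MOM ether
Product: 19 2-[8-methoxy-1-(methoxymethoxy)-6-methylnaphthalen-2-yl]-4,4,5,5-tetramethyl-1,3,2-dioxaborolane, via 2-lithionaphthalene 18 (not isolated)
Conditions: n-BuLi, TMEDA, THF, −78 → 0 °C; then iPrOBpin, −78 °C → rt; aq NH4Cl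
Reagents that add atoms: 2-isopropoxy-4,4,5,5-tetramethyl-1,3,2-dioxaborolane, CC(C)OB1OC(C)(C)C(C)(C)O1
Why: In this directed ortho-metalation the acetal oxygens guide butyllithium to C2, the only free position ortho to OMOM because the peri position carries OMe, and the aryllithium is trapped as the boronate.

**Fragment 3: bromonaphthoquinone 26 (half A)**

Step 9
Reactants: 20 methyl 3-methylbut-2-enoate
Product: 22 1-methoxy-3-methyl-1-(trimethylsilyloxy)buta-1,3-diene, via lithium dienolate 21 (not isolated)
Conditions: LiN(iPr)2, THF, −78 °C; then TMSCl, −78 °C → rt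
Reagents that add atoms: chlorotrimethylsilane, C[Si](C)(C)Cl
Why: Kinetic γ-deprotonation and O-silylation of the dienolate give the vinylogous silyl ketene acetal, a standard electron-rich diene.

Step 10
Reactants: 23 2,6-dibromo-1,4-benzoquinone; 22 diene
Product: 25 2-bromo-8-hydroxy-6-methyl-1,4-naphthoquinone, via Diels–Alder adduct 24 (not isolated)
Conditions: CH2Cl2, −30 °C → rt; then aq HCl–THF, rt
Reagents that add atoms: none
Why: In this bromine-directed Diels–Alder reaction the nucleophilic CH2 terminus of the diene bonds to the unsubstituted quinone carbon and the acetal carbon to C–Br, loss of HBr and MeOH plus silyl hydrolysis aromatise the new ring without an oxidant, and the surviving bromine sits beside the carbonyl that is peri to the new OH, which is the future C2.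

Step 11
Reactants: 25 bromohydroxynaphthoquinone
Product: 26 2-bromo-8-methoxy-6-methyl-1,4-naphthoquinone
Conditions: MeI, Ag2O, CH2Cl2, rt, dark
Reagents that add atoms: iodomethane, CI
Why: Neutral O-methylation with MeI/Ag2O is the usual way to alkylate a chelated peri-hydroxyquinone without base damage to the bromoquinone.

**Assembly**

Step 12
Reactants: 26 bromonaphthoquinone; 19 naphthylboronate
Product: 27 8-methoxy-2-[8-methoxy-1-(methoxymethoxy)-6-methylnaphthalen-2-yl]-6-methyl-1,4-naphthoquinone
Conditions: PdCl2(dppf) (5 mol %), K3PO4, dioxane–H2O, 70 °C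
Reagents that add atoms: none
Why: In this Suzuki–Miyaura coupling the vinylogous acyl bromide of the quinone adds readily to zerovalent palladium, so the C2–C2' bond should form under mild base around an axis with only two ortho substituents.

Step 13
Reactants: 27 arylnaphthoquinone
Product: 28 2-[5-bromo-8-methoxy-1-(methoxymethoxy)-6-methylnaphthalen-2-yl]-8-methoxy-6-methyl-1,4-naphthoquinone
Conditions: NBS (1.05 equiv), MeCN, 0 °C → rt, dark
Reagents that add atoms: N-bromosuccinimide, O=C1CCC(=O)N1Br
Why: In this electrophilic aromatic bromination the quinone half is inert to NBS and C5' is the most activated site of half B (alpha position, para to 8'-OMe and ortho to 6'-Me, the pattern that governs bromination of 4,5-dialkoxy-2-methylnaphthalenes), whereas C4' is para only to the twisted OMOM group on the ring that bears the electron-poor quinonyl group.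

Step 14
Reactants: 28 bromo-arylnaphthoquinone
Product: 30 5'-bromo-1-hydroxy-8,8'-dimethoxy-1'-(methoxymethoxy)-6,6'-dimethyl-[2,2'-binaphthalen]-4-yl trifluoromethanesulfonate, via hydroquinone 29 (not isolated)
Conditions: Na2S2O4, THF–H2O, rt, argon; then PhNTf2 (1.0 equiv), Et3N, CH2Cl2, 0 °C
Reagents that add atoms: N-phenylbis(trifluoromethanesulfonimide), O=S(=O)(N(c1ccccc1)S(=O)(=O)C(F)(F)F)C(F)(F)F
Why: Dithionite reduction is followed by chemoselective O-sulfonylation, because C1–OH of 29 is hydrogen-bonded to the peri OMe and flanked by the aryl group while C4–OH is free and open, so the C4 handle comes from the quinone oxygen and is never left to a bromination in which C5 (para to OMe, ortho to Me) would compete.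

Step 15
Reactants: 30 naphthol triflate
Product: 31 5'-bromo-8,8'-dimethoxy-1,1'-bis(methoxymethoxy)-6,6'-dimethyl-[2,2'-binaphthalen]-4-yl trifluoromethanesulfonate
Conditions: NaH, MOMCl, THF–DMF, 0 °C
Reagents that add atoms: chloromethyl methyl ether, COCCl
Why: Williamson-type O-alkylation through the preformed naphtholate overcomes the chelation and crowding of C1–OH, and the aryl triflate and bromide are stable at 0 °C.

Step 16
Reactants: 31 bromide/triflate; 10 furylboronate (2.6 equiv)
Product: 32 4,5'-bis(2-{(R)-2-[N-tosyl-N-((R)-4-(trimethylsilyl)but-3-yn-2-yl)amino]propyl}furan-3-yl)-8,8'-dimethoxy-1,1'-bis(methoxymethoxy)-6,6'-dimethyl-2,2'-binaphthalene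
Conditions: Pd(OAc)2 (10 mol %), SPhos (20 mol %), K3PO4, toluene–H2O (20:1), 95 °C
Reagents that add atoms: none
Why: In this twofold Suzuki–Miyaura coupling the biarylphosphine ligand is made for hindered C–Br and C–OTf partners, the five-membered furan lowers the steric demand at each new axis, the silyl caps keep the alkynes away from palladium, and bringing the finished side chain avoids any late lithiation of the binaphthalene.

Step 17
Reactants: 32 bis(silylalkyne)
Product: 33 4,5'-bis(2-{(R)-2-[N-((R)-but-3-yn-2-yl)-N-tosylamino]propyl}furan-3-yl)-8,8'-dimethoxy-1,1'-bis(methoxymethoxy)-6,6'-dimethyl-2,2'-binaphthalene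
Conditions: K2CO3 (cat.), MeOH–THF, rt
Reagents that add atoms: none
Why: Base-catalysed methanolysis of the C(sp)–Si bonds (protiodesilylation) is mild enough to leave the sulfonamides, the acetals and the propargylic stereocentres alone.

Step 18
Reactants: 33 bis(furan–yne)
Product: 35 4,5'-bis[(1R,3R)-8-hydroxy-1,3-dimethyl-2-tosyl-1,2,3,4-tetrahydroisoquinolin-5-yl]-8,8'-dimethoxy-1,1'-bis(methoxymethoxy)-6,6'-dimethyl-2,2'-binaphthalene, via twofold arene oxide 34 (not isolated)
Conditions: (Ph3P)AuNTf2 (5 mol % per alkyne), dry CH2Cl2 (0.03 M), rt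
Reagents that add atoms: none
Why: The cationic monovalent gold centre binds each terminal alkyne, furan C2 attacks the internal alkyne carbon to give a cyclopropyl gold carbenoid, this opens (furan C2–O and one cyclopropane bond break) to a Z-dienal gold carbene, the aldehyde oxygen closes on the carbene carbon (the former terminal CH) with release of gold, and the oxepine so formed tautomerises to arene oxide 34, which opens and loses H8 to give the phenol. The closest known reaction is the gold-catalysed intramolecular furan–alkyne phenol synthesis, which already turns N-tosyl-N-propargyl-2-(furan-2-yl)ethylamines into tetrahydroisoquinolin-8-ols; the 3-naphthyl group on the furan, the propargylic methyl group and the twofold execution are the only departures. Each N-ring closes 6-exo-dig (C4a–C8a), and each benzene ring closes by oxygen attack on the carbene to the seven-membered oxepine followed by its 6π electrocyclisation (C7–C8). No stereocentre is formed: C1 and C3 lie in the tether, take part in no bond change and keep their R,R (trans) relationship, while the two outer biaryl axes become hindered only now and are expected as atropisomer mixtures. The step needs oxygen on C8 and not on C7, which is secured because oxygen is delivered to the former terminal alkyne carbon and 34 opens towards the cation spread over C7, C5 and C8a, stabilised by the C5 naphthyl and the C8a alkyl group; the four-atom tether allows only the six-membered N-ring, and the masked naphthols leave no other nucleophile for the alkyne.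

Step 19
Reactants: 35 bis(N-tosyl) compound
Product: 36 4,5'-bis[(1R,3R)-8-hydroxy-1,3-dimethyl-1,2,3,4-tetrahydroisoquinolin-5-yl]-8,8'-dimethoxy-1,1'-bis(methoxymethoxy)-6,6'-dimethyl-2,2'-binaphthalene
Conditions: SmI2 (0.1 M in THF, added in portions until 35 is consumed), Et3N, H2O, rt
Reagents that add atoms: none
Why: Single-electron reductive N–S cleavage by divalent samarium activated with amine and water acts on hindered dialkyl tosylamides at room temperature, tolerates aryl ethers, acetals and phenols, and involves no stereocentre.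

Step 20
Reactants: 36 bis(MOM ether)
Product: 37 target, 4,5'-bis[(1R,3R)-8-hydroxy-1,3-dimethyl-1,2,3,4-tetrahydroisoquinolin-5-yl]-8,8'-dimethoxy-6,6'-dimethyl-[2,2'-binaphthalene]-1,1'-diol
Conditions: HCl, MeOH, 40 °C, argon; then aq NaHCO3
Reagents that add atoms: none
Why: Acid-catalysed acetal exchange with methanol removes both MOM groups in one operation, the methyl ethers, the protonated amines and the stereocentres are inert, and neutralisation gives the free base.

**Compound list**
1 | D-alaninol, (R)-2-aminopropan-1-ol | C[C@@H](N)CO | starting material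
2 | (R)-2-(tosylamino)propyl 4-methylbenzenesulfonate | C[C@@H](NS(=O)(=O)c1ccc(C)cc1)COS(=O)(=O)c1ccc(C)cc1 | intermediate
3 | (R)-2-methyl-1-tosylaziridine | C[C@@H]1CN1S(=O)(=O)c1ccc(C)cc1 | intermediate
4 | 3-bromofuran | Brc1ccoc1 | starting material
5 | 3-bromo-2-lithiofuran | [Li]c1occc1Br | intermediate
6 | (R)-N-[1-(3-bromofuran-2-yl)propan-2-yl]-4-methylbenzenesulfonamide | Brc1ccoc1C[C@@H](C)NS(=O)(=O)c1ccc(C)cc1 | intermediate
7 | (S)-4-(trimethylsilyl)but-3-yn-2-ol | C[C@H](O)C#C[Si](C)(C)C | starting material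
8 | N-[(R)-1-(3-bromofuran-2-yl)propan-2-yl]-4-methyl-N-[(R)-4-(trimethylsilyl)but-3-yn-2-yl]benzenesulfonamide | Brc1ccoc1C[C@@H](C)N([C@@H](C#C[Si](C)(C)C)C)S(=O)(=O)c1ccc(C)cc1 | intermediate
9 | 3-lithiofuran derived from 8 | [Li]c1ccoc1C[C@@H](C)N([C@@H](C#C[Si](C)(C)C)C)S(=O)(=O)c1ccc(C)cc1 | intermediate
10 | furan-3-yl pinacol boronate carrying the complete (R,R) side chain | CC1(C)OB(OC1(C)C)c1ccoc1C[C@@H](C)N([C@@H](C#C[Si](C)(C)C)C)S(=O)(=O)c1ccc(C)cc1 | intermediate
11 | (E)-but-2-enoyl chloride | C/C=C/C(=O)Cl | starting material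
12 | (E)-N,N-diethylbut-2-enamide | C/C=C/C(=O)N(CC)CC | intermediate
13 | 1-bromo-3-methoxy-5-methylbenzene | COc1cc(C)cc(Br)c1 | starting material
14 | lithium dienolate of 12 | C=CC=C(O[Li])N(CC)CC | intermediate
15 | 3-methoxy-5-methylbenzyne | COC1=CC(C)=CC#C1 | intermediate
16 | 8-methoxy-6-methylnaphthalen-1-ol | COc1cc(C)cc2cccc(O)c12 | intermediate
17 | 8-methoxy-1-(methoxymethoxy)-6-methylnaphthalene | COCOc1cccc2cc(C)cc(OC)c12 | intermediate
18 | 2-lithio-8-methoxy-1-(methoxymethoxy)-6-methylnaphthalene | COCOc1c([Li])ccc2cc(C)cc(OC)c12 | intermediate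
19 | 2-[8-methoxy-1-(methoxymethoxy)-6-methylnaphthalen-2-yl]-4,4,5,5-tetramethyl-1,3,2-dioxaborolane | COCOc1c(B2OC(C)(C)C(C)(C)O2)ccc2cc(C)cc(OC)c12 | intermediate
20 | methyl 3-methylbut-2-enoate | COC(=O)C=C(C)C | starting material
21 | lithium dienolate of 20 | COC(O[Li])=CC(C)=C | intermediate
22 | 1-methoxy-3-methyl-1-(trimethylsilyloxy)buta-1,3-diene | COC(O[Si](C)(C)C)=CC(C)=C | intermediate
23 | 2,6-dibromo-1,4-benzoquinone | O=C1C=C(Br)C(=O)C(Br)=C1 | starting material
24 | Diels–Alder adduct of 22 and 23 | COC1(O[Si](C)(C)C)C=C(C)CC2C(=O)C=C(Br)C(=O)C12Br | intermediate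
25 | 2-bromo-8-hydroxy-6-methyl-1,4-naphthoquinone | O=C1C(Br)=CC(=O)c2cc(C)cc(O)c12 | intermediate
26 | 2-bromo-8-methoxy-6-methyl-1,4-naphthoquinone | O=C1C(Br)=CC(=O)c2cc(C)cc(OC)c12 | intermediate
27 | 8-methoxy-2-[8-methoxy-1-(methoxymethoxy)-6-methylnaphthalen-2-yl]-6-methyl-1,4-naphthoquinone | COCOc1c(C2=CC(=O)c3cc(C)cc(OC)c3C2=O)ccc2cc(C)cc(OC)c12 | intermediate
28 | 2-[5-bromo-8-methoxy-1-(methoxymethoxy)-6-methylnaphthalen-2-yl]-8-methoxy-6-methyl-1,4-naphthoquinone | COCOc1c(C2=CC(=O)c3cc(C)cc(OC)c3C2=O)ccc2c(Br)c(C)cc(OC)c12 | intermediate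
29 | 5'-bromo-8,8'-dimethoxy-1'-(methoxymethoxy)-6,6'-dimethyl-[2,2'-binaphthalene]-1,4-diol | COc1cc(C)cc2c(O)cc(-c3ccc4c(Br)c(C)cc(OC)c4c3OCOC)c(O)c12 | intermediate
30 | 5'-bromo-1-hydroxy-8,8'-dimethoxy-1'-(methoxymethoxy)-6,6'-dimethyl-[2,2'-binaphthalen]-4-yl trifluoromethanesulfonate | COc1cc(C)cc2c(OS(=O)(=O)C(F)(F)F)cc(-c3ccc4c(Br)c(C)cc(OC)c4c3OCOC)c(O)c12 | intermediate
31 | 5'-bromo-8,8'-dimethoxy-1,1'-bis(methoxymethoxy)-6,6'-dimethyl-[2,2'-binaphthalen]-4-yl trifluoromethanesulfonate | COc1cc(C)cc2c(OS(=O)(=O)C(F)(F)F)cc(-c3ccc4c(Br)c(C)cc(OC)c4c3OCOC)c(OCOC)c12 | intermediate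
32 | bis(furan) binaphthalene with two silyl-capped (R,R) side chains | COc1cc(C)cc2c(-c3ccoc3C[C@@H](C)N([C@@H](C#C[Si](C)(C)C)C)S(=O)(=O)c3ccc(C)cc3)cc(-c3ccc4c(-c5ccoc5C[C@@H](C)N([C@@H](C#C[Si](C)(C)C)C)S(=O)(=O)c5ccc(C)cc5)c(C)cc(OC)c4c3OCOC)c(OCOC)c12 | intermediate
33 | bis(furan–yne) binaphthalene, N-tosyl, naphthols as MOM ethers (key-step precursor) | COc1cc(C)cc2c(-c3ccoc3C[C@@H](C)N([C@@H](C#C)C)S(=O)(=O)c3ccc(C)cc3)cc(-c3ccc4c(-c5ccoc5C[C@@H](C)N([C@@H](C#C)C)S(=O)(=O)c5ccc(C)cc5)c(C)cc(OC)c4c3OCOC)c(OCOC)c12 | intermediate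
34 | twofold 7,8-arene oxide of the two new carbocycles | COc1cc(C)cc2c(C3=CC4OC4C5=C3C[C@@H](C)N([C@@H]5C)S(=O)(=O)c3ccc(C)cc3)cc(-c3ccc4c(C5=CC6OC6C7=C5C[C@@H](C)N([C@@H]7C)S(=O)(=O)c5ccc(C)cc5)c(C)cc(OC)c4c3OCOC)c(OCOC)c12 | intermediate
35 | bis[(1R,3R)-N-tosyl-8-hydroxy-1,3-dimethyltetrahydroisoquinolin-5-yl] binaphthalene, naphthols as MOM ethers (key-step product) | COc1cc(C)cc2c(-c3ccc(O)c4c3C[C@@H](C)N([C@@H]4C)S(=O)(=O)c3ccc(C)cc3)cc(-c3ccc4c(-c5ccc(O)c6c5C[C@@H](C)N([C@@H]6C)S(=O)(=O)c5ccc(C)cc5)c(C)cc(OC)c4c3OCOC)c(OCOC)c12 | intermediate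
36 | bis[(1R,3R)-8-hydroxy-1,3-dimethyltetrahydroisoquinolin-5-yl] binaphthalene, naphthols as MOM ethers | COc1cc(C)cc2c(-c3ccc(O)c4c3C[C@@H](C)N[C@@H]4C)cc(-c3ccc4c(-c5ccc(O)c6c5C[C@@H](C)N[C@@H]6C)c(C)cc(OC)c4c3OCOC)c(OCOC)c12 | intermediate
37 | CNP0077060.1 | COc1cc(C)cc2c(-c3ccc(O)c4c3C[C@@H](C)N[C@@H]4C)cc(-c3ccc4c(-c5ccc(O)c6c5C[C@@H](C)N[C@@H]6C)c(C)cc(OC)c4c3O)c(O)c12 | target

**Totals and risks**

Total step count: 20. Longest linear sequence: 13 steps (5, 6, 7, 8, then 12 to 20).

Most likely to fail, first: step 18. The crowded 3-naphthylfuran may attack the gold–alkyne complex slowly. The catalyst may decay before the second half has reacted, so the reaction stalls at the half-cyclised stage. The carbene or arene oxide stage may also be diverted to other isomers. The fallback sets out from 8 and comes back at 35; it builds the arene on the small fragment, once, before any biaryl bond exists. K2CO3 in MeOH frees the alkyne of 8 to give N-[(R)-but-3-yn-2-yl]-N-[(R)-1-(3-bromofuran-2-yl)propan-2-yl]-4-methylbenzenesulfonamide F1. The gold-catalysed furan–yne isomerisation of this unhindered substrate gives (1R,3R)-5-bromo-1,3-dimethyl-2-tosyl-1,2,3,4-tetrahydroisoquinolin-8-ol F2. Miyaura borylation (B2pin2, PdCl2(dppf), KOAc, dioxane, 85 °C) gives (1R,3R)-1,3-dimethyl-5-(4,4,5,5-tetramethyl-1,3,2-dioxaborolan-2-yl)-2-tosyl-1,2,3,4-tetrahydroisoquinolin-8-ol F3. Twofold Suzuki–Miyaura coupling of F3 with 31 under the conditions of step 16 then gives 35.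

Second: step 3. The SN2 reaction between a secondary sulfonamide nitrogen and a secondary carbinol carbon may be sluggish. The activated alcohol may then eliminate to the enyne, and configuration may erode through ionisation. The fallback sets out from 5 (made from 4 as in step 2) and comes back at 8; it forms the C1–N bond with a small primary amine and sulfonylates afterwards.
- Furyllithium 5 opens commercial (R)-3-Boc-4-methyl-1,2,3-oxathiazolidine 2,2-dioxide at its CH2 to give (R)-N-Boc-N-[1-(3-bromofuran-2-yl)propan-2-yl]sulfamic acid F4.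
- HCl in dioxane–water strips the sulfate and the Boc group from F4 to give (R)-1-(3-bromofuran-2-yl)propan-2-amine F5.
- Alcohol 7 with MsCl and Et3N gives (S)-4-(trimethylsilyl)but-3-yn-2-yl methanesulfonate F6.
- F5 displaces the mesylate of F6 with inversion (K2CO3, MeCN, 50 °C) to give (R)-N-[(R)-1-(3-bromofuran-2-yl)propan-2-yl]-4-(trimethylsilyl)but-3-yn-2-amine F7.
- TsCl, pyridine and DMAP convert F7 into 8.

Third: step 16. Transmetalation of the ortho-substituted furylboronate to the hindered naphthylpalladium species may be slow. That would allow protodeboronation of 10, hydrolysis of the triflate, stalling after one coupling and loss of the silyl caps. The fallback sets out from 31 and comes back at 32; it makes both biaryl bonds with a furan that has no ortho substituent and grows the side chains afterwards.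
- 31 and commercial furan-3-boronic acid (same catalyst) give 4,5'-di(furan-3-yl)-8,8'-dimethoxy-1,1'-bis(methoxymethoxy)-6,6'-dimethyl-2,2'-binaphthalene F8.
- n-BuLi (2.2 equiv, THF, −78 → 0 °C) lithiates each 3-arylfuran at C2, the position favoured next to the aryl group. The MOM ethers have no free ortho position left. This gives the 4,5'-bis(2-lithiofuran-3-yl) derivative F9.
- F9 opens two equivalents of aziridine 3 to give the bis[(R)-2-(tosylamino)propyl] compound F10.
- Twofold alkylation of F10 with 7 as in step 3 gives 32.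

**Further compounds**
F1 | step 18 | N-[(R)-but-3-yn-2-yl]-N-[(R)-1-(3-bromofuran-2-yl)propan-2-yl]-4-methylbenzenesulfonamide | Brc1ccoc1C[C@@H](C)N([C@@H](C#C)C)S(=O)(=O)c1ccc(C)cc1
F2 | step 18 | (1R,3R)-5-bromo-1,3-dimethyl-2-tosyl-1,2,3,4-tetrahydroisoquinolin-8-ol | Brc1ccc(O)c2c1C[C@@H](C)N([C@@H]2C)S(=O)(=O)c1ccc(C)cc1
F3 | step 18 | (1R,3R)-1,3-dimethyl-5-(4,4,5,5-tetramethyl-1,3,2-dioxaborolan-2-yl)-2-tosyl-1,2,3,4-tetrahydroisoquinolin-8-ol | CC1(C)OB(OC1(C)C)c1ccc(O)c2c1C[C@@H](C)N([C@@H]2C)S(=O)(=O)c1ccc(C)cc1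
F4 | step 3 | (R)-N-Boc-N-[1-(3-bromofuran-2-yl)propan-2-yl]sulfamic acid | Brc1ccoc1C[C@@H](C)N(C(=O)OC(C)(C)C)S(=O)(=O)O
F5 | step 3 | (R)-1-(3-bromofuran-2-yl)propan-2-amine | Brc1ccoc1C[C@@H](C)N
F6 | step 3 | (S)-4-(trimethylsilyl)but-3-yn-2-yl methanesulfonate | C[C@H](OS(C)(=O)=O)C#C[Si](C)(C)C
F7 | step 3 | (R)-N-[(R)-1-(3-bromofuran-2-yl)propan-2-yl]-4-(trimethylsilyl)but-3-yn-2-amine | Brc1ccoc1C[C@@H](C)N[C@@H](C#C[Si](C)(C)C)C
F8 | step 16 | 4,5'-di(furan-3-yl)-8,8'-dimethoxy-1,1'-bis(methoxymethoxy)-6,6'-dimethyl-2,2'-binaphthalene | COc1cc(C)cc2c(-c3ccoc3)cc(-c3ccc4c(-c5ccoc5)c(C)cc(OC)c4c3OCOC)c(OCOC)c12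
F9 | step 16 | 4,5'-bis(2-lithiofuran-3-yl)-8,8'-dimethoxy-1,1'-bis(methoxymethoxy)-6,6'-dimethyl-2,2'-binaphthalene | COc1cc(C)cc2c(-c3ccoc3[Li])cc(-c3ccc4c(-c5ccoc5[Li])c(C)cc(OC)c4c3OCOC)c(OCOC)c12
F10 | step 16 | 4,5'-bis{2-[(R)-2-(tosylamino)propyl]furan-3-yl}-8,8'-dimethoxy-1,1'-bis(methoxymethoxy)-6,6'-dimethyl-2,2'-binaphthalene | COc1cc(C)cc2c(-c3ccoc3C[C@@H](C)NS(=O)(=O)c3ccc(C)cc3)cc(-c3ccc4c(-c5ccoc5C[C@@H](C)NS(=O)(=O)c5ccc(C)cc5)c(C)cc(OC)c4c3OCOC)c(OCOC)c12
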